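## Analysis of the target

Agrimol B (23) is a linear trimer of acylphloroglucinols. The central ring B carries arylmethyl groups at C1 and C3, hydroxyl groups at C2, C4 and C6 and a 2-methylbutanoyl group at C5. Each CH2 bridge leads to C3 of a ring A that bears butanoyl at C1, hydroxyl at C2 and C4, methyl at C5 and methoxy at C6. All eighteen ring carbons are substituted, and apart from the side-chain stereocentre the molecule has a mirror plane through ring B C2 and C5, so the two rings A are identical. The single stereocentre is the α-carbon of the ring B acyl group, (S); it has no partner, but it sits α to an aryl ketone and can epimerize by enolization. Sensitive features are the seven electron-rich phenols, the diarylmethane bridges (which can cleave and recombine in free methylenebis-phloroglucinols under acid or base) and the methyl ethers ortho to a ketone (cleaved by strong Lewis acids). The difficulty is threefold: an unsymmetrical A–B–A trimer must be made without the statistical scrambling of a formaldehyde condensation, ring A carries six different substituents with one O-methyl among three oxygens, and the chiral acyl group must be attached without racemization. The strategy reads ring B as the enol form of a cyclohexane-1,3,5-trione: C1–C2–C3 with its two CH2–aryl branches is a 2,4-dialkylated 3-oxopentanedioate, and C4–C5–C6 is a malonyl unit whose central carbon later takes the acyl group.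

## Retrosynthetic reasoning

**23 ⇐ 21.** The last operation should be neutral and release every masked function at once. Adding benzyl groups to the four ring A hydroxyls and benzyl ester groups to ring B C1 and C3 turns 23 into the non-aromatic triketone 21. Forward, hydrogenolysis must cleave four benzyl ethers and two benzyl esters; the diacid 22 so formed is a doubly activated β-keto acid, so decarboxylation and tautomerization to the aromatic triol need no further reagent. The finished trimer and its stereocentre never meet a Lewis acid or a base.

**21 ⇐ 18 + 19.** The bond between ring B C5 and the acyl carbon is cut next. In 18 this carbon is the CH2 of a cyclic 1,3-dione, the only strong carbon acid in the molecule, so it can be acylated by carbodiimide activation of the chiral-pool acid 19 followed by O-to-C acyl transfer. This puts the stereocentre in as late as possible and avoids a Friedel–Crafts acylation with its Lewis acid.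

**18 ⇐ 15 + 16.** Ring B is opened at C1–C6 and C3–C4. These cuts separate the ring into the malonyl unit of malonyl dichloride 16 and the keto diester 15, in which both bridges and both complete rings A are already in place. The ester groups at C1 and C3 make the two α-carbons acidic enough for soft enolization and hold the new ring as a trione. The forward reaction has to achieve two C-acylations, each creating a quaternary carbon, the second closing the ring.

**15 ⇐ 14 + 10; 14 ⇐ 13 + 10; 13 ⇐ 11.** The two bonds between the α-carbons and the benzylic CH2 groups are cut one after the other. The bridges are thus made by enolate alkylation and not by electrophilic substitution on a phenol, which removes the scrambling problem. The symmetry of the target is used, since the same bromide 10 serves for both rings A. The two alkylations are run as separate operations: the first gives the monoalkylated keto diester 14, and in 14 the still unsubstituted α′-CH2 is the more acidic and less hindered position, which sends the second arylmethyl group to the other side of the ketone. Benzyl esters are chosen so that they leave in the same final hydrogenolysis; 13 comes from 11 by ester exchange.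

**10 ⇐ 9 ⇐ 8 ⇐ 6.** The benzylic carbon is traced back to a formyl group at the one unsubstituted ring carbon of 6. Formylation there has no regiochemical choice. Reduction of the aldehyde and bromination of the alcohol are functional-group steps that the hindered aryl ketone should tolerate.

**6 ⇐ 5 ⇐ 3.** The oxygen pattern is set by the differing reactivity of the three hydroxyls of 3. The para hydroxyl is free of chelation, and of the two ortho hydroxyls one is squeezed between the C-methyl and the butanoyl group. Twofold benzylation should leave exactly that one, which is the oxygen that carries the methyl ether in ring A.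

**3 ⇐ 1 + 2.** The butanoyl group is introduced by Friedel–Crafts acylation of 1, whose two free ring carbons are equivalent. A ring that carried the O-methyl group from the start but neither carbon substituent would need three substitutions of uncertain regiochemistry, which is why the C-methyl group is bought with the starting material instead.

## Alternatives that were turned down

**Alternative 1:** Both rings A are disconnected at C4–C5 and C6–C1. C5 and C6 with their methyl and methoxy groups come from 1-methoxyprop-1-yne A2. The other four carbons of each ring A come from a 3-tert-butoxycyclobutenone attached through the bridge carbon to a finished, tribenzylated and already (S)-acylated ring B, the bis(cyclobutenone) A1.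
- Forward key step: heating A1 with A2 opens each cyclobutenone to a vinylketene, which adds to the alkyne; ring opening and 6π closure give both rings A as phenols in A3 (double Danheiser benzannulation).
- For: the polarity of the ynol ether fixes the methyl group next to the new hydroxyl and the methoxy group next to the methyl. The chosen route depends on a selective benzylation for this, so alternative 1 is stronger on that point. The step is thermal and neutral.
- Against: two benzannulations must succeed on one molecule. A1 needs a long preparation on a ring B that already carries the epimerizable ketone, which then passes through prolonged heating. A3 still lacks both butanoyl groups at ring A C1; these would have to be put in by Lewis-acid chemistry beside tert-butyl ethers, a free phenol and the chiral ketone, and three kinds of oxygen protection must then be removed.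
- Comparison: the chosen strategy brings rings A in complete and needs only two steps after its key step. Its price is a key step without direct precedent.

**Alternative 2:** The two ring A C1–C(=O) bonds are disconnected, each ketone carbon being drawn from the butanoate ester on the neighbouring C2 oxygen. The precursor is the dibromo heptabutanoate A4 of the acyl-free trimer.
- Forward key step: halogen–lithium exchange with an alkyllithium at very low temperature at both C1 bromines; each aryllithium attacks the adjacent ester (anionic Fries rearrangement) to give A5.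
- For: the position of each butanoyl group is fixed by the bromine and by proximity, the esters serve as protection and as acyl source, and no ring has to be built. The anionic Fries rearrangement is well known, so on precedent for the key step this alternative is stronger than the chosen one.
- Against: A4 carries seven enolizable esters that compete with the exchange and with the wanted shift, and five must survive. The acyl-free A–B–A skeleton has to be made first, which brings back the unsymmetrical methylene coupling. The chiral acyl group must still be introduced afterwards on a pentaester, followed by five ester cleavages under conditions that can epimerize the α-carbon and break the bridges.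
- Comparison: the chosen strategy offers an unambiguous assembly of the trimer, a late and mild introduction of the chiral acyl group and one neutral global deprotection.

**Alternative 3:** Ring B is disconnected at C2–C3 and C4–C5. C3 and C4 come from the ynol ether A7, which carries one ring A-methyl group. The other four ring B carbons come from the cyclobutenone A6, which carries the second.
- Forward key step: thermal Danheiser benzannulation of A6 with A7 gives ring B directly as the phenol A8.
- For: it builds the same ring as the chosen strategy, convergently, with a reaction type that has good precedent for alkoxyalkynes and 3-alkoxycyclobutenones. No quaternary carbon is made and ring B is aromatic at once. On the security of the key step alternative 3 is stronger.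
- Against: the symmetry of the target is not used, since A6 and A7 are two different ring A derivatives, each with its own multi-step preparation. A8 lacks all three acyl groups (both ring A C1 positions and ring B C5 are unsubstituted). Three acylations at three electron-rich positions of similar reactivity would follow, with Lewis acids beside tert-butyl ethers and with the risk of racemizing the chiral acyl chloride.
- Comparison: in the chosen strategy both rings A come from one bromide with their ketones in place, and the chiral acyl group goes onto the only carbon acid present.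

Key step: step 10

## Route

Assumption: 2-methylbenzene-1,3,5-triol (1) is taken as a purchasable compound.

Abbreviations: Ar = 2,6-bis(benzyloxy)-3-butanoyl-4-methoxy-5-methylphenyl; Ar′ = 3-butanoyl-2,6-dihydroxy-4-methoxy-5-methylphenyl. The cyclic triones 18, 21 and 22 are written as keto forms although they should exist largely as enols, and as mixtures at their two quaternary ring carbons.

Step 1
Reactants: 1 2-methylbenzene-1,3,5-triol; 2 butanoyl chloride
Product: 3 1-(2,4,6-trihydroxy-3-methylphenyl)butan-1-one
Conditions: AlCl3 (3 equiv), PhNO2/CH2Cl2, 0 °C to rt; aq. HCl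
Reagents that add atoms: none
Why: Friedel–Crafts acylation of a phloroglucinol; the two unsubstituted ring carbons of 1 are equivalent, so only one C-acyl product can form, and the new ketone deactivates the ring against a second acylation.

Step 2
Reactants: 3 1-(2,4,6-trihydroxy-3-methylphenyl)butan-1-one
Product: 5 1-[4,6-bis(benzyloxy)-2-hydroxy-3-methylphenyl]butan-1-one, via para-monobenzyl ether 4 (not isolated)
Conditions: BnBr (2.05 equiv), K2CO3, DMF, rt
Reagents that add atoms: benzyl bromide, BrCc1ccccc1
Why: Williamson ether synthesis; the unchelated para hydroxyl should react first (4), and of the two chelated ortho hydroxyls the one beside the ring hydrogen should be benzylated in preference to the one wedged between the C-methyl and the butanoyl group. The polar aprotic solvent favours O- over C-benzylation.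

Step 3
Reactants: 5 1-[4,6-bis(benzyloxy)-2-hydroxy-3-methylphenyl]butan-1-one
Product: 6 1-[4,6-bis(benzyloxy)-2-methoxy-3-methylphenyl]butan-1-one
Conditions: MeI, K2CO3, DMF, 50 °C
Reagents that add atoms: iodomethane, CI
Why: Williamson methylation of the remaining chelated phenol under slightly more forcing conditions; it also removes the 2-hydroxyaryl ketone motif, which would divert the next step towards a chromone.

Step 4
Reactants: 6 1-[4,6-bis(benzyloxy)-2-methoxy-3-methylphenyl]butan-1-one
Product: 8 2,6-bis(benzyloxy)-3-butanoyl-4-methoxy-5-methylbenzaldehyde, via aryl iminium chloride 7 (not isolated)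
Conditions: POCl3, DMF, 0 to 50 °C; then aq. NaOAc
Reagents that add atoms: N,N-dimethylformamide, CN(C)C=O; water, O
Why: Vilsmeier–Haack formylation at the only unsubstituted ring carbon, which is ortho to both benzyloxy groups and para to the methoxy group; the butanoyl group is twisted out of conjugation by its two ortho substituents and should deactivate little. Hydrolysis of 7 on work-up gives the aldehyde, and benzyl ethers tolerate the reagent.

Step 5
Reactants: 8 2,6-bis(benzyloxy)-3-butanoyl-4-methoxy-5-methylbenzaldehyde
Product: 9 1-[2,4-bis(benzyloxy)-3-(hydroxymethyl)-6-methoxy-5-methylphenyl]butan-1-one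
Conditions: NaBH4, THF/MeOH, 0 °C
Reagents that add atoms: none
Why: Chemoselective hydride reduction; the aldehyde should be reduced much faster than the electron-rich aryl ketone, which is shielded by two ortho substituents.

Step 6
Reactants: 9 1-[2,4-bis(benzyloxy)-3-(hydroxymethyl)-6-methoxy-5-methylphenyl]butan-1-one
Product: 10 1-[2,4-bis(benzyloxy)-3-(bromomethyl)-6-methoxy-5-methylphenyl]butan-1-one
Conditions: CBr4, PPh3, CH2Cl2, 0 °C; used directly
Reagents that add atoms: tetrabromomethane, BrC(Br)(Br)Br
Why: Appel bromination under neutral conditions, which spares the benzyl ethers; the electron-rich benzylic bromide cannot alkylate itself because its ring has no free position.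

Step 7
Reactants: 11 dimethyl 3-oxopentanedioate
Product: 13 dibenzyl 3-oxopentanedioate, via benzyl methyl 3-oxopentanedioate 12 (not isolated)
Conditions: BnOH (5 equiv), DMAP (cat.), toluene, reflux, MeOH distilled off
Reagents that add atoms: benzyl alcohol, OCc1ccccc1
Why: Transesterification of a β-keto ester; both ester groups are β to the ketone, so both exchange, and removal of methanol drives the equilibrium.

Step 8
Reactants: 13 dibenzyl 3-oxopentanedioate; 10 1-[2,4-bis(benzyloxy)-3-(bromomethyl)-6-methoxy-5-methylphenyl]butan-1-one
Product: 14 dibenzyl 2-(ArCH2)-3-oxopentanedioate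
Conditions: 13 (1.5 equiv), NaH (1.05 equiv), THF/DMF, 0 °C; then 10 (1.0 equiv) added slowly, 0 °C to rt; excess 13 recovered
Reagents that add atoms: none
Why: Enolate C-alkylation of a β-keto ester with a benzylic bromide; the excess of 13 and the slow addition of 10 should hold back a second alkylation, so that the monoalkylated keto diester can be isolated. The ring A ketone of 10 is a far weaker carbon acid and stays untouched.

Step 9
Reactants: 14 dibenzyl 2-(ArCH2)-3-oxopentanedioate; 10 1-[2,4-bis(benzyloxy)-3-(bromomethyl)-6-methoxy-5-methylphenyl]butan-1-one
Product: 15 dibenzyl 2,4-bis(ArCH2)-3-oxopentanedioate (mixture of diastereomers)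
Conditions: NaH (1.05 equiv), THF/DMF, 0 °C; then 10 (1.05 equiv), 0 °C to rt
Reagents that add atoms: none
Why: Second enolate C-alkylation of the β-keto ester; in 14 the unsubstituted α′-CH2 is more acidic and less hindered than the already substituted α-CH, so the second bulky arylmethyl group should enter at the other α-carbon. The two stereocentres of 15 are epimerizable and form as a mixture, which is of no consequence because both are replaced in the next step.

Step 10
Reactants: 15 dibenzyl 2,4-bis(ArCH2)-3-oxopentanedioate; 16 malonyl dichloride
Product: 18 dibenzyl 1,3-bis(ArCH2)-2,4,6-trioxocyclohexane-1,3-dicarboxylate (mixture of diastereomers), via C-acylated acyl chloride 17 (not isolated)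
Conditions: MgCl2 (2.5 equiv), Et3N (3.3 equiv), MeCN/CH2Cl2, 0 °C, 1 h; then 16 (1.05 equiv) in CH2Cl2, slow addition at high dilution, −20 °C to rt; aq. citric acid
Reagents that add atoms: none
Why: Proposed new method: MgCl2 and Et3N convert one β-keto ester terminus of 15 into a chelated magnesium enolate, which is C-acylated by one acyl chloride group of 16 to give 17; enolization of the second terminus then lets its α-carbon attack the remaining acyl chloride (or the acylketene formed from it by loss of HCl) and close ring B. The closest known reactions are the MgCl2/Et3N C-acylation of malonates and β-keto esters by acid chlorides and the cyclocondensation of 3-oxoglutarate esters with malonic acid derivatives to phloroglucinol dicarboxylates; what has not been shown is the twofold acylation at carbons that both become quaternary. Ring B closes by a 6-exo-trig attack of the enolate carbon on the acyl carbon, which is favoured whether the enolate double bond lies inside or outside the new ring. The two new quaternary centres (ring B C1 and C3) form without control as a cis/trans mixture, which is harmless because both become sp2 carbons in step 12. The step needs C- over O-acylation at both termini and ring closure over chain growth: chelation of the keto ester oxygens to magnesium leaves carbon as the nucleophilic site, an O-acylated enol lactone by-product should still be convertible into 18 by acyl transfer, and slow addition of 16 at high dilution favours the intramolecular second acylation. Only the two α-carbons of the 3-oxopentanedioate are acidic enough for this base system, so the ring A ketones, the benzyl ethers and the benzyl esters should be spectators. Product 18 is an acidic cyclic 1,3-dione, and its deprotonation by the third equivalent of amine withdraws it from further acylation.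

Step 11
Reactants: 18 dibenzyl 1,3-bis(ArCH2)-2,4,6-trioxocyclohexane-1,3-dicarboxylate; 19 (2S)-2-methylbutanoic acid
Product: 21 dibenzyl 1,3-bis(ArCH2)-5-[(2S)-2-methylbutanoyl]-2,4,6-trioxocyclohexane-1,3-dicarboxylate, via enol ester 20 (not isolated)
Conditions: DCC, DMAP (1.2 equiv), CH2Cl2, 0 °C to rt
Reagents that add atoms: none
Why: Steglich-type O-acylation of the cyclic 1,3-dione gives enol ester 20, which DMAP should convert by O-to-C acyl transfer (acylpyridinium/dione enolate ion pair) into the 2-acyl-1,3-dione, as known for cyclohexane-1,3-diones and 2,2,4,4-tetrasubstituted cyclohexane-1,3,5-triones. The (S) centre comes unchanged from 19; no Lewis acid is used, and the product is enolized within the ring tricarbonyl system and not towards the side-chain α-carbon.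

Step 12
Reactants: 21 dibenzyl 1,3-bis(ArCH2)-5-[(2S)-2-methylbutanoyl]-2,4,6-trioxocyclohexane-1,3-dicarboxylate
Product: 23 agrimol B, (2S)-1-[3,5-bis(Ar′CH2)-2,4,6-trihydroxyphenyl]-2-methylbutan-1-one, via trioxo diacid 22 (not isolated)
Conditions: H2 (1 atm), Pd/C, EtOAc, rt, then 40 °C
Reagents that add atoms: none
Why: Hydrogenolysis of four benzyl ethers and two benzyl esters; each carboxyl group of 22 sits on a carbon between two ring carbonyls and should be lost as a β-keto acid, after which the trione tautomerizes to the aromatic ring B. The neutral conditions should leave the aryl ketones, the methyl ethers and the α-stereocentre untouched, and the two quaternary centres disappear.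

## Compound list

1 | 2-methylbenzene-1,3,5-triol | Cc1c(O)cc(O)cc1O | starting material
2 | butanoyl chloride | CCCC(=O)Cl | starting material
3 | 1-(2,4,6-trihydroxy-3-methylphenyl)butan-1-one | CCCC(=O)c1c(O)cc(O)c(C)c1O | intermediate
4 | 1-[4-(benzyloxy)-2,6-dihydroxy-3-methylphenyl]butan-1-one | CCCC(=O)c1c(O)cc(OCc2ccccc2)c(C)c1O | intermediate
5 | 1-[4,6-bis(benzyloxy)-2-hydroxy-3-methylphenyl]butan-1-one | CCCC(=O)c1c(OCc2ccccc2)cc(OCc2ccccc2)c(C)c1O | intermediate
6 | 1-[4,6-bis(benzyloxy)-2-methoxy-3-methylphenyl]butan-1-one | CCCC(=O)c1c(OCc2ccccc2)cc(OCc2ccccc2)c(C)c1OC | intermediate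
7 | N-{[2,6-bis(benzyloxy)-3-butanoyl-4-methoxy-5-methylphenyl]methylidene}-N-methylmethanaminium chloride | CCCC(=O)c1c(OCc2ccccc2)c(C=[N+](C)C)c(OCc2ccccc2)c(C)c1OC.[Cl-] | intermediate
8 | 2,6-bis(benzyloxy)-3-butanoyl-4-methoxy-5-methylbenzaldehyde | CCCC(=O)c1c(OCc2ccccc2)c(C=O)c(OCc2ccccc2)c(C)c1OC | intermediate
9 | 1-[2,4-bis(benzyloxy)-3-(hydroxymethyl)-6-methoxy-5-methylphenyl]butan-1-one | CCCC(=O)c1c(OCc2ccccc2)c(CO)c(OCc2ccccc2)c(C)c1OC | intermediate
10 | 1-[2,4-bis(benzyloxy)-3-(bromomethyl)-6-methoxy-5-methylphenyl]butan-1-one | CCCC(=O)c1c(OCc2ccccc2)c(CBr)c(OCc2ccccc2)c(C)c1OC | intermediate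
11 | dimethyl 3-oxopentanedioate | COC(=O)CC(=O)CC(=O)OC | starting material
12 | benzyl methyl 3-oxopentanedioate | COC(=O)CC(=O)CC(=O)OCc1ccccc1 | intermediate
13 | dibenzyl 3-oxopentanedioate | O=C(CC(=O)OCc1ccccc1)CC(=O)OCc1ccccc1 | intermediate
14 | dibenzyl 2-{[2,6-bis(benzyloxy)-3-butanoyl-4-methoxy-5-methylphenyl]methyl}-3-oxopentanedioate | O=C(OCc4ccccc4)C(Cc2c(OCc4ccccc4)c(C)c(OC)c(C(=O)CCC)c2OCc4ccccc4)C(=O)CC(=O)OCc4ccccc4 | intermediate
15 | dibenzyl 2,4-bis{[2,6-bis(benzyloxy)-3-butanoyl-4-methoxy-5-methylphenyl]methyl}-3-oxopentanedioate (mixture of diastereomers) | O=C(OCc4ccccc4)C(Cc2c(OCc4ccccc4)c(C)c(OC)c(C(=O)CCC)c2OCc4ccccc4)C(=O)C(Cc3c(OCc4ccccc4)c(C)c(OC)c(C(=O)CCC)c3OCc4ccccc4)C(=O)OCc4ccccc4 | intermediate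
16 | malonyl dichloride | O=C(Cl)CC(Cl)=O | starting material
17 | dibenzyl 2,4-bis{[2,6-bis(benzyloxy)-3-butanoyl-4-methoxy-5-methylphenyl]methyl}-2-(3-chloro-3-oxopropanoyl)-3-oxopentanedioate | O=C(OCc4ccccc4)C(Cc2c(OCc4ccccc4)c(C)c(OC)c(C(=O)CCC)c2OCc4ccccc4)(C(=O)CC(=O)Cl)C(=O)C(Cc3c(OCc4ccccc4)c(C)c(OC)c(C(=O)CCC)c3OCc4ccccc4)C(=O)OCc4ccccc4 | intermediate
18 | dibenzyl 1,3-bis{[2,6-bis(benzyloxy)-3-butanoyl-4-methoxy-5-methylphenyl]methyl}-2,4,6-trioxocyclohexane-1,3-dicarboxylate (mixture of diastereomers) | O=C1CC(=O)C(Cc2c(OCc4ccccc4)c(C)c(OC)c(C(=O)CCC)c2OCc4ccccc4)(C(=O)OCc4ccccc4)C(=O)C1(Cc3c(OCc4ccccc4)c(C)c(OC)c(C(=O)CCC)c3OCc4ccccc4)C(=O)OCc4ccccc4 | intermediate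
19 | (2S)-2-methylbutanoic acid | CC[C@H](C)C(=O)O | starting material
20 | dibenzyl 1,3-bis{[2,6-bis(benzyloxy)-3-butanoyl-4-methoxy-5-methylphenyl]methyl}-4-{[(2S)-2-methylbutanoyl]oxy}-2,6-dioxocyclohex-4-ene-1,3-dicarboxylate | O=C1C=C(OC(=O)[C@@H](C)CC)C(Cc2c(OCc4ccccc4)c(C)c(OC)c(C(=O)CCC)c2OCc4ccccc4)(C(=O)OCc4ccccc4)C(=O)C1(Cc3c(OCc4ccccc4)c(C)c(OC)c(C(=O)CCC)c3OCc4ccccc4)C(=O)OCc4ccccc4 | intermediate
21 | dibenzyl 1,3-bis{[2,6-bis(benzyloxy)-3-butanoyl-4-methoxy-5-methylphenyl]methyl}-5-[(2S)-2-methylbutanoyl]-2,4,6-trioxocyclohexane-1,3-dicarboxylate | O=C1C(C(=O)[C@@H](C)CC)C(=O)C(Cc2c(OCc4ccccc4)c(C)c(OC)c(C(=O)CCC)c2OCc4ccccc4)(C(=O)OCc4ccccc4)C(=O)C1(Cc3c(OCc4ccccc4)c(C)c(OC)c(C(=O)CCC)c3OCc4ccccc4)C(=O)OCc4ccccc4 | intermediate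
22 | 1,3-bis{[3-butanoyl-2,6-dihydroxy-4-methoxy-5-methylphenyl]methyl}-5-[(2S)-2-methylbutanoyl]-2,4,6-trioxocyclohexane-1,3-dicarboxylic acid | O=C1C(C(=O)[C@@H](C)CC)C(=O)C(Cc2c(O)c(C)c(OC)c(C(=O)CCC)c2O)(C(=O)O)C(=O)C1(Cc3c(O)c(C)c(OC)c(C(=O)CCC)c3O)C(=O)O | intermediate
23 | agrimol B, (2S)-1-[3,5-bis({3-butanoyl-2,6-dihydroxy-4-methoxy-5-methylphenyl}methyl)-2,4,6-trihydroxyphenyl]-2-methylbutan-1-one | CCCC(=O)c1c(O)c(Cc2c(O)c(Cc3c(O)c(C)c(OC)c(C(=O)CCC)c3O)c(O)c(C(=O)[C@@H](C)CC)c2O)c(O)c(C)c1OC | target

## Step count and least certain steps

Total: 12 steps. Longest linear sequence: 11 steps (steps 1–6 and 8–12 from 1); step 7 is a one-step side branch that joins at step 8.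

**Step 10 (key step, Proposed new method).**
- What may go wrong: O-acylation of the enolates and chain growth in place of the second C-acylation; dehydrohalogenation of 16 by the amine to a ketene that polymerizes; retro-Claisen opening of the congested, non-enolizable tricarbonyl product during work-up.
- Why: each C-acylation has to create a quaternary carbon beside a bulky arylmethyl group, and at those carbons the usual driving force of product deprotonation is missing.
- Fallback (known chemistry; sets out from 9 and 19, returns at 23): 19 is converted with oxalyl chloride into (2S)-2-methylbutanoyl chloride F1, which acylates phloroglucinol (AlCl3, PhNO2/CH2Cl2) to give (2S)-2-methyl-1-(2,4,6-trihydroxyphenyl)butan-1-one F2. Acid-catalysed Friedel–Crafts benzylation of F2 with two equivalents of alcohol 9 (Sc(OTf)3 cat., MeNO2/CH2Cl2) follows; the cation from 9 is stabilized by three alkoxy groups and F2 has exactly two free ring carbons. This should give tetra-O-benzyl agrimol B F3, and hydrogenolysis (H2, Pd/C, EtOAc) leads to 23.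

**Step 2.**
- What may go wrong: loss of site selectivity between the two chelated hydroxyls, and some C-benzylation at the free ring carbon.
- Why: the preference rests only on the steric difference between a neighbouring methyl group and a neighbouring hydrogen.
- Fallback (sets out from 2, returns at 6): Friedel–Crafts acylation of phloroglucinol with 2 gives 1-(2,4,6-trihydroxyphenyl)butan-1-one F4. Dibenzylation, unambiguous here because the two ortho hydroxyls are equivalent, gives 1-[2,4-bis(benzyloxy)-6-hydroxyphenyl]butan-1-one F5. Iodination ortho to the free hydroxyl (N-iodosuccinimide) gives 1-[4,6-bis(benzyloxy)-2-hydroxy-3-iodophenyl]butan-1-one F6. O-methylation gives 1-[4,6-bis(benzyloxy)-3-iodo-2-methoxyphenyl]butan-1-one F7. Suzuki–Miyaura methylation (trimethylboroxine, Pd(PPh3)4, K2CO3, dioxane) then gives 6.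

**Step 4.**
- What may go wrong: attack of the chloroiminium reagent on the enolizable butanoyl ketone in place of the ring, or no reaction at the ring carbon.
- Why: the ring position is flanked by two benzyloxy groups and lies meta to a ketone.
- Fallback (sets out from 6, returns at 9): bromination with N-bromosuccinimide at the single free ring position gives 1-[2,4-bis(benzyloxy)-3-bromo-6-methoxy-5-methylphenyl]butan-1-one F8. Stille coupling with (tributylstannyl)methanol (Pd(PPh3)4, dioxane, 100 °C) gives alcohol 9 directly, so that step 5 is not needed.

**Step 9.**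
- What may go wrong: slow substitution at the di-ortho-substituted benzylic carbon, with O-alkylation or a second alkylation at the already substituted α-carbon taking over.
- Why: the electrophile is hindered, the enolate of 14 is ambident, and the site selectivity rests on the difference between a CH2 and a substituted CH.
- Fallback (sets out from 14 and 9, returns at 15; no new compound, F0): dehydrative C-alkylation of the β-keto ester 14 with the benzylic alcohol 9 under Lewis acid catalysis (Bi(OTf)3 cat., MeNO2, rt). The reaction runs through the stabilized benzylic cation and the less hindered enol, so it needs neither the bromide 10 nor a base, and any enol ether formed can revert under the acidic conditions.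

**Step 11.**
- What may go wrong: erosion of configuration by ketene formation from the acylpyridinium ion, stalling at the enol ester 20, or nucleophilic ring cleavage of 18 by DMAP.
- Why: the acyl donor is α-branched and the ring ketone between the two quaternary carbons cannot enolize.
- Fallback (sets out from 18, returns at 23): hydrogenolysis of 18 (H2, Pd/C, EtOAc) with loss of both carboxyl groups gives 2,4-bis{[3-butanoyl-2,6-dihydroxy-4-methoxy-5-methylphenyl]methyl}benzene-1,3,5-triol F9. Friedel–Crafts acylation with (2S)-2-methylbutanoyl chloride F1 (made from 19 as in the fallback for step 10; BF3·OEt2, dioxane) at the only unsubstituted ring carbon of F9 gives 23. Rings A are fully substituted, so C-acylation can occur only on ring B.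

## Further compounds

F1 | step 10 | (2S)-2-methylbutanoyl chloride | CC[C@H](C)C(=O)Cl
F2 | step 10 | (2S)-2-methyl-1-(2,4,6-trihydroxyphenyl)butan-1-one | CC[C@H](C)C(=O)c1c(O)cc(O)cc1O
F3 | step 10 | (2S)-1-[3,5-bis({2,6-bis(benzyloxy)-3-butanoyl-4-methoxy-5-methylphenyl}methyl)-2,4,6-trihydroxyphenyl]-2-methylbutan-1-one | CCCC(=O)c1c(OCc4ccccc4)c(Cc2c(O)c(Cc3c(OCc4ccccc4)c(C)c(OC)c(C(=O)CCC)c3OCc4ccccc4)c(O)c(C(=O)[C@@H](C)CC)c2O)c(OCc4ccccc4)c(C)c1OC
F4 | step 2 | 1-(2,4,6-trihydroxyphenyl)butan-1-one | CCCC(=O)c1c(O)cc(O)cc1O
F5 | step 2 | 1-[2,4-bis(benzyloxy)-6-hydroxyphenyl]butan-1-one | CCCC(=O)c1c(OCc2ccccc2)cc(OCc2ccccc2)cc1O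
F6 | step 2 | 1-[4,6-bis(benzyloxy)-2-hydroxy-3-iodophenyl]butan-1-one | CCCC(=O)c1c(OCc2ccccc2)cc(OCc2ccccc2)c(I)c1O
F7 | step 2 | 1-[4,6-bis(benzyloxy)-3-iodo-2-methoxyphenyl]butan-1-one | CCCC(=O)c1c(OCc2ccccc2)cc(OCc2ccccc2)c(I)c1OC
F8 | step 4 | 1-[2,4-bis(benzyloxy)-3-bromo-6-methoxy-5-methylphenyl]butan-1-one | CCCC(=O)c1c(OCc2ccccc2)c(Br)c(OCc2ccccc2)c(C)c1OC
F0 | step 9 | none | none
F9 | step 11 | 2,4-bis{[3-butanoyl-2,6-dihydroxy-4-methoxy-5-methylphenyl]methyl}benzene-1,3,5-triol | CCCC(=O)c1c(O)c(Cc2c(O)cc(O)c(Cc3c(O)c(C)c(OC)c(C(=O)CCC)c3O)c2O)c(O)c(C)c1OC
A1 | alternative 1 | (2S)-1-{2,4,6-tris(benzyloxy)-3,5-bis[(2-tert-butoxy-4-oxocyclobut-2-en-1-yl)methyl]phenyl}-2-methylbutan-1-one | CC[C@H](C)C(=O)c1c(OCc4ccccc4)c(CC2C(=O)C=C2OC(C)(C)C)c(OCc4ccccc4)c(CC3C(=O)C=C3OC(C)(C)C)c1OCc4ccccc4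
A2 | alternative 1 | 1-methoxyprop-1-yne | CC#COC
A3 | alternative 1 | (2S)-1-{2,4,6-tris(benzyloxy)-3,5-bis[(6-tert-butoxy-2-hydroxy-4-methoxy-3-methylphenyl)methyl]phenyl}-2-methylbutan-1-one | COc1cc(OC(C)(C)C)c(Cc2c(OCc4ccccc4)c(C(=O)[C@@H](C)CC)c(OCc4ccccc4)c(Cc3c(O)c(C)c(OC)cc3OC(C)(C)C)c2OCc4ccccc4)c(O)c1C
A4 | alternative 2 | 2,4-bis{[3-bromo-2,6-bis(butanoyloxy)-4-methoxy-5-methylphenyl]methyl}benzene-1,3,5-triyl tributanoate | CCCC(=O)Oc1c(Br)c(OC)c(C)c(OC(=O)CCC)c1Cc2c(OC(=O)CCC)cc(OC(=O)CCC)c(Cc3c(OC(=O)CCC)c(C)c(OC)c(Br)c3OC(=O)CCC)c2OC(=O)CCC
A5 | alternative 2 | 2,4-bis{[3-butanoyl-6-(butanoyloxy)-2-hydroxy-4-methoxy-5-methylphenyl]methyl}benzene-1,3,5-triyl tributanoate | CCCC(=O)c1c(O)c(Cc2c(OC(=O)CCC)c(Cc3c(OC(=O)CCC)c(C)c(OC)c(C(=O)CCC)c3O)c(OC(=O)CCC)cc2OC(=O)CCC)c(OC(=O)CCC)c(C)c1OC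
A6 | alternative 3 | 4-{[2,6-bis(benzyloxy)-4-methoxy-3-methylphenyl]methyl}-3-tert-butoxycyclobut-2-en-1-one | O=C1C=C(OC(C)(C)C)C1Cc2c(OCc4ccccc4)c(C)c(OC)cc2OCc4ccccc4
A7 | alternative 3 | 1,3-bis(benzyloxy)-2-(3-tert-butoxyprop-2-yn-1-yl)-5-methoxy-4-methylbenzene | CC(C)(C)OC#CCc3c(OCc4ccccc4)c(C)c(OC)cc3OCc4ccccc4
A8 | alternative 3 | 2,6-bis{[2,6-bis(benzyloxy)-4-methoxy-3-methylphenyl]methyl}-3,5-di-tert-butoxyphenol | COc1cc(OCc4ccccc4)c(Cc2c(O)c(Cc3c(OCc4ccccc4)c(C)c(OC)cc3OCc4ccccc4)c(OC(C)(C)C)cc2OC(C)(C)C)c(OCc4ccccc4)c1C
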